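## Retrosynthetic overview

Rings: A = oxepene, B = its fused cyclohexane, C = right-hand cyclohexane, D = oxepanone.

1. Sodwanone S ⇐ ketal hydrolysis and closure of ring A (last ring) by 7-endo opening of a gem-dimethyl epoxide by the ring-B allylic OH ⇐ ring-B alkylidene epoxy diol ⇐ desilylation and Barton removal of a CO2H from the linker CH2 next to ring B.
2. Key disconnection: the bond between the ring-B quaternary carbon (CH3, linker) and the linker CH2, made by Ireland–Claisen rearrangement of an ester that tethers the two halves. Enabling feature: this quaternary carbon is allylic to the trisubstituted alkene of ring A (A/B fusion carbon = CH of ring A), so linker-CH2–C(quaternary)–C=CH is the γ,δ-unsaturated-acid pattern of a [3,3] shift once a carboxyl sits on that CH2; the retro-shift moves the alkene into ring B and puts the ester oxygen on the future ring-A CH, whose configuration controls the quaternary centre.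
3. Ester ⇐ right-hand acid (rings C and D, three-carbon acid arm, ketone as dioxolane, tertiary OH as TES ether) + left-hand allylic alcohol (ring B, (R)-carbinol, (S)-epoxide side chain).
4. Right half: (2E,6E)-farnesyl acetate ⇒ Shi diepoxide ⇒ two-carbon homologation to a tert-butyl ester ⇒ one cationic cascade closing ring D (oxepane), ring C (cyclohexane) and a temporary δ-lactone.
5. Left half: ring B from propanal + methyl vinyl ketone (Michael/aldol), then β-methylation–dehydrogenation, α-iodination, CBS reduction, formylation, allylboration, cross-metathesis, Shi epoxidation. Ring order: D and C (one step), B, then A last.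

Key step: step 20

Assumption: each chiral catalyst is taken to follow its accepted model of induction (given in the Why lines); if a sense proved opposite, the antipodal catalyst would be used and nothing else would change.

## Route

**Right-hand fragment**

Step 1
Reactants: 1 (2E,6E)-farnesyl acetate
Product: 2 (2E,6S,7S,10S)-6,7:10,11-diepoxy-3,7,11-trimethyldodec-2-en-1-yl acetate
Conditions: L-fructose-derived Shi ketone (0.6 equiv), KHSO5 (Oxone, 2KHSO5·KHSO4·K2SO4), K2CO3, Bu4NHSO4, MeCN/CH2(OMe)2/aq. Na2B4O7 buffer, 0 °C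
Reagents that add atoms: potassium peroxymonosulfate, [K+].[O-]S(=O)(=O)OO
Why: Shi asymmetric epoxidation: the chiral dioxirane should epoxidise the two electron-rich trisubstituted alkenes through a spiro transition state to give the (6S,7S) and (10S) epoxides with the L-fructose-derived ketone, while the 2,3-alkene is spared because the allylic acetoxy group deactivates it.

Step 2
Reactants: 2 diepoxy acetate
Product: 3 (2E,6S,7S,10S)-6,7:10,11-diepoxy-3,7,11-trimethyldodec-2-en-1-ol
Conditions: K2CO3 (0.2 equiv), MeOH, 0 °C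
Reagents that add atoms: none
Why: Base-catalysed transesterification (methanolysis) frees the allylic alcohol while the trisubstituted epoxides are inert to methoxide at 0 °C and no stereocentre is touched.

Step 3
Reactants: 3 diepoxy alcohol
Product: 5 (2E,6S,7S,10S)-1-bromo-6,7:10,11-diepoxy-3,7,11-trimethyldodec-2-ene, via mesylate 4 (not isolated)
Conditions: MsCl, Et3N, CH2Cl2, −40 °C; then LiBr, THF, 0 °C
Reagents that add atoms: lithium bromide, [Li+].[Br-]
Why: Mesylation followed by SN2 displacement with bromide at the primary allylic carbon should proceed without allylic transposition or epoxide opening at low temperature.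

Step 4
Reactants: 5 allylic bromide
Product: 6 tert-butyl (4E,8S,9S,12S)-8,9:12,13-diepoxy-5,9,13-trimethyltetradec-4-enoate
Conditions: tert-butyl acetate, LiN(i-Pr)2, THF, −78 °C; then 5, DMPU, −78 → −20 °C
Reagents that add atoms: tert-butyl acetate, CC(=O)OC(C)(C)C
Why: SN2 alkylation of a lithium ester enolate by a primary allylic bromide adds the two carbons of the future linker/acid arm and places a tert-butyl ester where it can later terminate the cascade.

Step 5
Reactants: 6 diepoxy tert-butyl ester
Product: 8 tricyclic hydroxy δ-lactone (3S,5aS,6S,7S,9aS; rings D and C plus lactone), via TMS ether 7 (not isolated)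
Conditions: TMSOTf (1.1 equiv), 2,6-di-tert-butyl-4-methylpyridine (1.5 equiv), CH2Cl2, −78 °C; then 1 M HCl, THF, 0 °C
Reagents that add atoms: none
Why: Epoxide-opening oxa/carbacyclization cascade (cationic polycyclization): the silyl-activated terminal epoxide is attacked at its tertiary carbon by the internal epoxide oxygen (ring D, 7-endo), the epoxonium ion is opened at its tertiary carbon by the (E)-alkene through a chair transition state (ring C, 6-endo) and the tertiary cation is captured by the ester carbonyl with loss of isobutene (δ-lactone), so that the ring-fusion CH–O keeps the epoxide configuration, the angular carbon is inverted (trans fusion) and anti addition across the E-alkene puts the side arm and the lactone oxygen equatorial.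

Step 6
Reactants: 8 hydroxy δ-lactone
Product: 9 keto δ-lactone (3-oxo analogue of 8)
Conditions: Dess–Martin periodinane, NaHCO3, CH2Cl2, 23 °C
Reagents that add atoms: none
Why: Dess–Martin oxidation of the only free (secondary) alcohol installs the ring-D ketone under buffered conditions that leave the lactone and the remaining stereocentres untouched.

Step 7
Reactants: 9 keto δ-lactone
Product: 10 dioxolane-protected δ-lactone
Conditions: Me3SiOCH2CH2OSiMe3, TMSOTf (5 mol%), CH2Cl2, −78 → −20 °C
Reagents that add atoms: 1,2-bis(trimethylsilyloxy)ethane, C[Si](C)(C)OCCO[Si](C)(C)C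
Why: Aprotic Noyori ketalisation masks the hindered ketone so that the ester of step 19 is the only enolisable carbonyl in the key step.

Step 8
Reactants: 10 ketal lactone
Product: 13 3-[(5aS,6S,7S,9aS)-3,3-ethylenedioxy-2,2,5a,7-tetramethyl-7-(triethylsilyloxy)decahydro-1-benzoxepin-6-yl]propanoic acid, via lithium carboxylate 11 (not isolated), via bis-silyl derivative 12 (not isolated)
Conditions: LiOH, THF/H2O, 23 °C, evaporate; then Et3SiOTf, 2,6-lutidine, CH2Cl2, 0 → 23 °C; then K2CO3, MeOH/H2O, 0 °C, pH 5 buffer
Reagents that add atoms: lithium hydroxide, [Li+].[OH-]; triethylsilyl triflate, CC[Si](CC)(CC)OS(=O)(=O)C(F)(F)F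
Why: Saponification of the lactone, silylation of carboxylate and tertiary alkoxide, and selective hydrolysis of the labile silyl ester should give the free acid with the tertiary alcohol blocked, so that relactonisation is impossible and no stereocentre is touched.

**Left-hand fragment**

Step 9
Reactants: 14 propanal; 15 methyl vinyl ketone
Product: 16 (S)-2-methyl-5-oxohexanal
Conditions: (R)-α,α-diphenylprolinol trimethylsilyl ether (10 mol%), ethyl 3,4-dihydroxybenzoate (20 mol%), neat, 4 °C
Reagents that add atoms: none
Why: Enamine-catalysed asymmetric Michael addition: the (E)-enamine of propanal should add to the enone from the face opposite the bulky diarylsilyloxymethyl group, which sets the (S) methyl-bearing centre with the (R)-catalyst.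

Step 10
Reactants: 16 keto aldehyde
Product: 17 (S)-4-methylcyclohex-2-en-1-one
Conditions: LiOH (0.1 equiv), i-PrOH, 23 °C
Reagents that add atoms: none
Why: Intramolecular aldol condensation (the ring closure of a Robinson annulation) forms ring B, and mild base is used so that the stereocentre, which ends up γ to the carbonyl, is not epimerised.

Step 11
Reactants: 17 enone
Product: 19 (S)-3,4-dimethylcyclohex-2-en-1-one, via TMS enol ether 18 (not isolated)
Conditions: MeLi (2 equiv), CuI, Et2O, 0 °C; 17, Me3SiCl, −78 °C; then Pd(OAc)2 (10 mol%), O2 (1 atm), DMSO, 23 °C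
Reagents that add atoms: lithium dimethylcuprate, [Li+].C[Cu-]C
Why: Cuprate conjugate addition with in situ silylation gives a regiodefined silyl enol ether, and Saegusa–Ito dehydrogenation (divalent palladium enolate, β-hydride elimination) returns the enone with the new methyl on the β-carbon, which erases the transient centre and does not involve the (S) centre.

Step 12
Reactants: 19 dimethyl enone
Product: 20 (S)-2-iodo-3,4-dimethylcyclohex-2-en-1-one
Conditions: I2, pyridine, CH2Cl2, 0 → 23 °C
Reagents that add atoms: iodine, II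
Why: Pyridine-mediated α-iodination of the enone (addition–elimination, Johnson iodination) should install the vinyl iodide that later turns the α-carbon into a nucleophile.

Step 13
Reactants: 20 iodo enone
Product: 21 (1S,4S)-2-iodo-3,4-dimethylcyclohex-2-en-1-ol
Conditions: (R)-2-methyl-CBS-oxazaborolidine (0.2 equiv), BH3·SMe2, THF, −30 °C; MeOH quench
Reagents that add atoms: none
Why: Corey–Bakshi–Shibata reduction: the oxazaborolidine–borane complex treats the iodoalkene carbon as the large group and should deliver hydride under reagent control to give the (1S) carbinol, trans to the ring methyl.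

Step 14
Reactants: 21 iodo alcohol
Product: 22 tert-butyl{[(1S,4S)-2-iodo-3,4-dimethylcyclohex-2-en-1-yl]oxy}dimethylsilane
Conditions: t-BuMe2SiCl, imidazole, DMF, 23 °C
Reagents that add atoms: tert-butyldimethylsilyl chloride, CC(C)(C)[Si](C)(C)Cl
Why: Standard silylation protects the ring-B carbinol with a group that survives organolithium, oxidant and amide base and is removed by fluoride in step 22.

Step 15
Reactants: 22 silyl ether
Product: 24 (3S,6S)-6-(tert-butyldimethylsilyloxy)-2,3-dimethylcyclohex-1-ene-1-carbaldehyde, via vinyllithium 23 (not isolated)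
Conditions: t-BuLi (2.1 equiv), Et2O, −78 °C; then DMF, −78 → 0 °C; aq. NH4Cl
Reagents that add atoms: N,N-dimethylformamide, CN(C)C=O
Why: Iodine–lithium exchange gives the vinyllithium with retention of the tetrasubstituted alkene, and formylation with DMF introduces the carbon that becomes the CH of the ring-A alkene.

Step 16
Reactants: 24 enal
Product: 25 (1R)-1-[(3S,6S)-6-(tert-butyldimethylsilyloxy)-2,3-dimethylcyclohex-1-en-1-yl]but-3-en-1-ol
Conditions: allylboronic acid pinacol ester, (R)-TRIP [(R)-3,3′-bis(2,4,6-triisopropylphenyl)-1,1′-binaphthyl-2,2′-diyl hydrogen phosphate] (5 mol%), toluene, −30 °C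
Reagents that add atoms: allylboronic acid pinacol ester, C=CCB1OC(C)(C)C(C)(C)O1
Why: Chiral-phosphoric-acid-catalysed allylboration through a closed chair transition state should give the (R)-carbinol under catalyst control, by analogy with aromatic and conjugated aldehydes; this centre later relays chirality to the quaternary carbon.

Step 17
Reactants: 25 homoallylic alcohol
Product: 26 (1R)-1-[(3S,6S)-6-(tert-butyldimethylsilyloxy)-2,3-dimethylcyclohex-1-en-1-yl]-4-methylpent-3-en-1-ol
Conditions: 2-methyl-2-butene (excess), second-generation Grubbs catalyst RuCl2(=CHPh)(H2IMes)(PCy3) (5 mol%), CH2Cl2, 40 °C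
Reagents that add atoms: 2-methyl-2-butene, CC=C(C)C
Why: Olefin cross-metathesis converts the terminal vinyl group into the trisubstituted prenyl alkene, and the tetrasubstituted ring alkene is inert to the ruthenium carbene.

Step 18
Reactants: 26 prenyl alcohol
Product: 27 (1R)-1-[(3S,6S)-6-(tert-butyldimethylsilyloxy)-2,3-dimethylcyclohex-1-en-1-yl]-2-[(2S)-3,3-dimethyloxiran-2-yl]ethan-1-ol
Conditions: L-fructose-derived Shi ketone (0.3 equiv), KHSO5 (Oxone, 2KHSO5·KHSO4·K2SO4), K2CO3, Bu4NHSO4, MeCN/CH2(OMe)2/aq. Na2B4O7 buffer, 0 °C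
Reagents that add atoms: potassium peroxymonosulfate, [K+].[O-]S(=O)(=O)OO
Why: Shi asymmetric epoxidation: the dioxirane should epoxidise the accessible trisubstituted alkene through the spiro transition state to give the (S)-epoxide, and should leave the hindered tetrasubstituted ring alkene that is flanked by two allylic oxygens.

**Union and end game**

Step 19
Reactants: 13 right-hand acid; 27 left-hand alcohol
Product: 28 ester of alcohol 27 with acid 13
Conditions: EDC·HCl, DMAP, CH2Cl2, 0 → 23 °C
Reagents that add atoms: none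
Why: Steglich-type carbodiimide esterification of an unhindered carboxylic acid with the secondary allylic alcohol tethers the two halves under neutral conditions that spare epoxide, ketal and silyl ethers, with retention at the carbinol carbon.

Step 20
Reactants: 28 ester
Product: 31 rearranged acid (new quaternary carbon bonded to the CO2H-bearing linker carbon), via silyl ketene acetal 29 (not isolated), via TMS ester 30 (not isolated)
Conditions: LiN(i-Pr)2 (1.5 equiv), Me3SiCl/Et3N, THF, −78 → 23 °C; then toluene, 80 °C; pH 5 buffer work-up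
Reagents that add atoms: none
Why: Ireland–Claisen rearrangement: the ester α-CH2 is deprotonated and O-silylated, and the silyl ketene acetal undergoes a concerted suprafacial [3,3] shift in which the carbinol C–O bond breaks, the bond from the ketene-acetal carbon (the future linker CH2) to the methyl-bearing alkene carbon of ring B forms, and the double bond moves to the fusion carbon and the side-chain CH, exactly where the ring-A alkene must be. The closest known reaction type is the Ireland–Claisen rearrangement of esters of 2-alkylcyclohex-1-enyl carbinols, which builds ring quaternary carbons next to an exocyclic alkene. No ring is closed; the two halves, held so far only by the ester tether, become joined by a C–C bond. The quaternary stereocentre is set by 1,3-chirality transfer from the (R)-carbinol carbon: with the carbinol hydrogen eclipsing the ring alkene toward the vinylic methyl, the oxygen lies on the ring face that carries the secondary methyl, so the new bond forms on that face (cis to the secondary methyl, trans to the silyloxy group) and the side-chain CH2 ends cis to the silyloxy-bearing carbon (Z), as ring A requires; the CO2H-bearing carbon is an unassigned centre that step 21 erases. The step needs this chirality transfer to override the usual preference for attack anti to the neighbouring secondary methyl, and this is secured because the competing transition state would press the side-chain CH2 against the vinylic methyl (A(1,3) strain on a tetrasubstituted alkene) while delivery is intramolecular. Chemoselectivity rests on the ester being the only enolisable carbonyl and on epoxide, ketal and silyl ethers being inert to the amide base at low temperature.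

Step 21
Reactants: 31 rearranged acid
Product: 33 coupled silyl-protected epoxide (linker now CH2CH2), via Barton ester 32 (not isolated)
Conditions: N-hydroxypyridine-2-thione, DCC, DMAP (cat.), CH2Cl2, 0 °C, dark; then PhSH (20 equiv), hν (tungsten lamp), benzene, 10 °C
Reagents that add atoms: none
Why: Barton reductive decarboxylation: the thiohydroxamate ester fragments under light, CO2 is lost and the secondary radical is reduced by thiophenol, a fast hydrogen donor chosen to outrun rearrangement of a radical that sits next to the quaternary allylic carbon.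

Step 22
Reactants: 33 silyl-protected epoxide
Product: 34 (1S,2Z,3S,4S)-2-{2-[(2S)-3,3-dimethyloxiran-2-yl]ethylidene}-3-{2-[(5aS,6S,7S,9aS)-3,3-ethylenedioxy-7-hydroxy-2,2,5a,7-tetramethyldecahydro-1-benzoxepin-6-yl]ethyl}-3,4-dimethylcyclohexan-1-ol
Conditions: Bu4NF, THF, 0 → 40 °C
Reagents that add atoms: none
Why: Fluoride-mediated desilylation removes the secondary TBS ether and the tertiary TES ether, while epoxide, ketal and alkene are stable to Bu4NF.

Step 23
Reactants: 34 epoxy diol
Product: 36 Sodwanone S, via ketal 35 (not isolated)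
Conditions: (+)-camphor-10-sulfonic acid (10 mol%), CH2Cl2, −20 → 0 °C; then p-TsOH, THF/H2O, 40 °C
Reagents that add atoms: water, O
Why: Acid-catalysed intramolecular epoxide opening by the ring-B allylic hydroxyl at the gem-dimethyl carbon (7-endo-tet, SN1-like) should close ring A with the carbinol C–O bond untouched, which gives the (S)-alcohol, and aqueous acid then hydrolyses the dioxolane to the ring-D ketone.

## Compound list

1 | (2E,6E)-farnesyl acetate | CC(=O)OC/C=C(\C)CC/C=C(\C)CCC=C(C)C | starting material
2 | (2E,6S,7S,10S)-6,7:10,11-diepoxy-3,7,11-trimethyldodec-2-en-1-yl acetate | CC(=O)OC/C=C(\C)CC[C@@H]1O[C@@]1(C)CC[C@@H]1OC1(C)C | intermediate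
3 | (2E,6S,7S,10S)-6,7:10,11-diepoxy-3,7,11-trimethyldodec-2-en-1-ol | OC/C=C(\C)CC[C@@H]1O[C@@]1(C)CC[C@@H]1OC1(C)C | intermediate
4 | methanesulfonate of 3 | CS(=O)(=O)OC/C=C(\C)CC[C@@H]1O[C@@]1(C)CC[C@@H]1OC1(C)C | intermediate
5 | (2E,6S,7S,10S)-1-bromo-6,7:10,11-diepoxy-3,7,11-trimethyldodec-2-ene | BrC/C=C(\C)CC[C@@H]1O[C@@]1(C)CC[C@@H]1OC1(C)C | intermediate
6 | tert-butyl (4E,8S,9S,12S)-8,9:12,13-diepoxy-5,9,13-trimethyltetradec-4-enoate | CC(C)(C)OC(=O)CC/C=C(\C)CC[C@@H]1O[C@@]1(C)CC[C@@H]1OC1(C)C | intermediate
7 | O-trimethylsilyl ether of 8 | O=C1CC[C@H]2[C@]3(C)CC[C@H](O[Si](C)(C)C)C(C)(C)O[C@H]3CC[C@]2(C)O1 | intermediate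
8 | (3S,5aS,6S,7S,9aS)-3-hydroxy-2,2,5a,7-tetramethyldecahydro-1-benzoxepine-6-propanoic acid 7-O-lactone (δ-lactone; ring D trans-fused to ring C, angular and carbinol methyls axial and cis, side arm and lactone oxygen equatorial) | O=C1CC[C@H]2[C@]3(C)CC[C@H](O)C(C)(C)O[C@H]3CC[C@]2(C)O1 | intermediate
9 | 3-oxo analogue of 8 (keto δ-lactone) | O=C1CC[C@H]2[C@]3(C)CCC(=O)C(C)(C)O[C@H]3CC[C@]2(C)O1 | intermediate
10 | 3,3-ethylenedioxy analogue of 9 (dioxolane-protected δ-lactone) | O=C1CC[C@H]2[C@]3(C)CCC4(OCCO4)C(C)(C)O[C@H]3CC[C@]2(C)O1 | intermediate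
11 | lithium 3-[(5aS,6S,7S,9aS)-3,3-ethylenedioxy-7-hydroxy-2,2,5a,7-tetramethyldecahydro-1-benzoxepin-6-yl]propanoate | [Li+].[O-]C(=O)CC[C@H]1[C@]2(C)CCC3(OCCO3)C(C)(C)O[C@H]2CC[C@]1(C)O | intermediate
12 | triethylsilyl ester of 13 | CC[Si](CC)(CC)OC(=O)CC[C@H]1[C@]2(C)CCC3(OCCO3)C(C)(C)O[C@H]2CC[C@]1(C)O[Si](CC)(CC)CC | intermediate
13 | 3-[(5aS,6S,7S,9aS)-3,3-ethylenedioxy-2,2,5a,7-tetramethyl-7-(triethylsilyloxy)decahydro-1-benzoxepin-6-yl]propanoic acid (right-hand acid) | OC(=O)CC[C@H]1[C@]2(C)CCC3(OCCO3)C(C)(C)O[C@H]2CC[C@]1(C)O[Si](CC)(CC)CC | intermediate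
14 | propanal | CCC=O | starting material
15 | methyl vinyl ketone (but-3-en-2-one) | CC(=O)C=C | starting material
16 | (S)-2-methyl-5-oxohexanal | C[C@H](C=O)CCC(C)=O | intermediate
17 | (S)-4-methylcyclohex-2-en-1-one | C[C@H]1CCC(=O)C=C1 | intermediate
18 | trimethylsilyl enol ether of trans-3,4-dimethylcyclohexanone (4S) | C[C@H]1CCC(O[Si](C)(C)C)=C[C@@H]1C | intermediate
19 | (S)-3,4-dimethylcyclohex-2-en-1-one | C[C@H]1CCC(=O)C=C1C | intermediate
20 | (S)-2-iodo-3,4-dimethylcyclohex-2-en-1-one | C[C@H]1CCC(=O)C(I)=C1C | intermediate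
21 | (1S,4S)-2-iodo-3,4-dimethylcyclohex-2-en-1-ol | C[C@H]1CC[C@H](O)C(I)=C1C | intermediate
22 | tert-butyl{[(1S,4S)-2-iodo-3,4-dimethylcyclohex-2-en-1-yl]oxy}dimethylsilane | C[C@H]1CC[C@H](O[Si](C)(C)C(C)(C)C)C(I)=C1C | intermediate
23 | [(3S,6S)-6-(tert-butyldimethylsilyloxy)-2,3-dimethylcyclohex-1-en-1-yl]lithium | C[C@H]1CC[C@H](O[Si](C)(C)C(C)(C)C)C([Li])=C1C | intermediate
24 | (3S,6S)-6-(tert-butyldimethylsilyloxy)-2,3-dimethylcyclohex-1-ene-1-carbaldehyde | C[C@H]1CC[C@H](O[Si](C)(C)C(C)(C)C)C(C=O)=C1C | intermediate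
25 | (1R)-1-[(3S,6S)-6-(tert-butyldimethylsilyloxy)-2,3-dimethylcyclohex-1-en-1-yl]but-3-en-1-ol | C[C@H]1CC[C@H](O[Si](C)(C)C(C)(C)C)C([C@H](O)CC=C)=C1C | intermediate
26 | (1R)-1-[(3S,6S)-6-(tert-butyldimethylsilyloxy)-2,3-dimethylcyclohex-1-en-1-yl]-4-methylpent-3-en-1-ol | C[C@H]1CC[C@H](O[Si](C)(C)C(C)(C)C)C([C@H](O)CC=C(C)C)=C1C | intermediate
27 | (1R)-1-[(3S,6S)-6-(tert-butyldimethylsilyloxy)-2,3-dimethylcyclohex-1-en-1-yl]-2-[(2S)-3,3-dimethyloxiran-2-yl]ethan-1-ol (left-hand alcohol) | C[C@H]1CC[C@H](O[Si](C)(C)C(C)(C)C)C([C@H](O)C[C@@H]2OC2(C)C)=C1C | intermediate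
28 | (1R)-1-[(3S,6S)-6-(tert-butyldimethylsilyloxy)-2,3-dimethylcyclohex-1-en-1-yl]-2-[(2S)-3,3-dimethyloxiran-2-yl]ethyl ester of acid 13 | C[C@H]1CC[C@H](O[Si](C)(C)C(C)(C)C)C([C@H](OC(=O)CC[C@H]2[C@]3(C)CCC4(OCCO4)C(C)(C)O[C@H]3CC[C@]2(C)O[Si](CC)(CC)CC)C[C@@H]5OC5(C)C)=C1C | intermediate
29 | O-trimethylsilyl ketene acetal of 28 (C=C geometry not assigned) | C[C@H]1CC[C@H](O[Si](C)(C)C(C)(C)C)C([C@H](OC(O[Si](C)(C)C)=CC[C@H]2[C@]3(C)CCC4(OCCO4)C(C)(C)O[C@H]3CC[C@]2(C)O[Si](CC)(CC)CC)C[C@@H]5OC5(C)C)=C1C | intermediate
30 | trimethylsilyl ester of 31 | C[C@H]1CC[C@H](O[Si](C)(C)C(C)(C)C)/C(=C\C[C@@H]2OC2(C)C)[C@@]1(C)C(C(=O)O[Si](C)(C)C)C[C@H]3[C@]4(C)CCC5(OCCO5)C(C)(C)O[C@H]4CC[C@]3(C)O[Si](CC)(CC)CC | intermediate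
31 | rearranged acid: 3-[right-hand bicycle of 13]-2-[ring-B quaternary carbon]propanoic acid; ring B has the acid arm cis to the secondary methyl and trans to OTBS, exocyclic alkene Z (side-chain CH2 cis to the silyloxy carbon); α-carbon not assigned | C[C@H]1CC[C@H](O[Si](C)(C)C(C)(C)C)/C(=C\C[C@@H]2OC2(C)C)[C@@]1(C)C(C(=O)O)C[C@H]3[C@]4(C)CCC5(OCCO5)C(C)(C)O[C@H]4CC[C@]3(C)O[Si](CC)(CC)CC | intermediate
32 | 2-thioxopyridin-1(2H)-yl ester (Barton ester) of 31 | C[C@H]1CC[C@H](O[Si](C)(C)C(C)(C)C)/C(=C\C[C@@H]2OC2(C)C)[C@@]1(C)C(C(=O)ON6C=CC=CC6=S)C[C@H]3[C@]4(C)CCC5(OCCO5)C(C)(C)O[C@H]4CC[C@]3(C)O[Si](CC)(CC)CC | intermediate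
33 | tert-butyl{[(1S,2Z,3S,4S)-2-{2-[(2S)-3,3-dimethyloxiran-2-yl]ethylidene}-3,4-dimethyl-3-{2-[(5aS,6S,7S,9aS)-3,3-ethylenedioxy-2,2,5a,7-tetramethyl-7-(triethylsilyloxy)decahydro-1-benzoxepin-6-yl]ethyl}cyclohexyl]oxy}dimethylsilane | C[C@H]1CC[C@H](O[Si](C)(C)C(C)(C)C)/C(=C\C[C@@H]2OC2(C)C)[C@@]1(C)CC[C@H]3[C@]4(C)CCC5(OCCO5)C(C)(C)O[C@H]4CC[C@]3(C)O[Si](CC)(CC)CC | intermediate
34 | (1S,2Z,3S,4S)-2-{2-[(2S)-3,3-dimethyloxiran-2-yl]ethylidene}-3-{2-[(5aS,6S,7S,9aS)-3,3-ethylenedioxy-7-hydroxy-2,2,5a,7-tetramethyldecahydro-1-benzoxepin-6-yl]ethyl}-3,4-dimethylcyclohexan-1-ol | C[C@H]1CC[C@H](O)/C(=C\C[C@@H]2OC2(C)C)[C@@]1(C)CC[C@H]3[C@]4(C)CCC5(OCCO5)C(C)(C)O[C@H]4CC[C@]3(C)O | intermediate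
35 | Sodwanone S ethylene ketal (ring-D ketone as 1,3-dioxolane) | C[C@H]1CC[C@@H]2OC(C)(C)[C@@H](O)CC=C2[C@@]1(C)CC[C@H]1[C@]2(C)CCC3(OCCO3)C(C)(C)O[C@H]2CC[C@]1(C)O | intermediate
36 | Sodwanone S | C[C@H]1CC[C@@H]2OC(C)(C)[C@@H](O)CC=C2[C@@]1(C)CC[C@H]1[C@]2(C)CCC(=O)C(C)(C)O[C@H]2CC[C@]1(C)O | target

## Step count and risks

Total step count: 23. Longest linear sequence: 15 steps (steps 9–18, then 19–23); the right-hand branch (steps 1–8) is 8 steps.

The three steps most likely to fail:

**Step 5.** The tertiary ring-C cation may lose a proton, or the internal epoxide may open in a 5-exo sense, before the ester carbonyl captures the cation, so that olefin mixtures form in place of the lactone. The fallback sets out from 6 and returns at 8, and separates lactone formation from the cascade. Cyclization under the same TMSOTf conditions followed by desilylation would give the exocyclic-methylene tert-butyl ester F1 (the endocyclic isomers behave alike). A Brønsted acid (CF3SO3H, cat., CH2Cl2, −40 °C, or HCO2H) would then protonate the alkene in the Markovnikov sense under reversible conditions, and the ester would close the δ-lactone with loss of isobutene (acid-mediated olefin lactonization), which gives 8.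

**Step 21.** The secondary radical formed on loss of CO2 lies next to the quaternary allylic carbon and may undergo 3-exo closure and reopening (1,2-vinyl shift), or the thiyl radical may add to the alkene, before hydrogen transfer. The fallback sets out from 27 and 13 and returns at 33, so it also replaces steps 19 and 20 and carries no carboxyl group into the union. Alcohol 27 with PhNCO (DMAP, cat.) would give N-phenylcarbamate F2. Acid 13 would give primary iodide F3 by Barton iododecarboxylation (N-hydroxypyridine-2-thione, DCC; then CHI3, hν), where the primary radical is remote from any alkene. Exchange with t-BuLi (Et2O, −78 °C) would give alkyllithium F4 (not isolated). Deprotonation of F2 with MeLi, addition of CuI and then F4 would effect a carbamate-directed syn-SN2′ organocopper substitution. The alkyl group is delivered to the methyl-bearing alkene carbon of ring B on the face of the carbamate oxygen, the same face as in the [3,3] shift, and this gives 33 directly.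

**Step 23.** The ring-B hydroxyl may attack the secondary epoxide carbon (6-exo) in competition with the tertiary one (7-endo), which would give a dihydropyranyl carbinol. The fallback sets out from 33 and returns at 35, and replaces epoxide opening by Markovnikov alkoxymercuration. Diethylaluminium 2,2,6,6-tetramethylpiperidide, Et2Al(NC9H18), in toluene at 0 °C would isomerise the epoxide to allylic alcohol F5 (β-elimination toward a methyl group, carbinol C–O bond untouched). Bu4NF would give triol F6. Hg(OCOCF3)2 (CH2Cl2/MeCN, 0 °C) would add the ring-B hydroxyl to the 1,1-disubstituted alkene, where oxygen can only bond to the tertiary carbon (seven-membered ring), to give organomercurial F7 (not isolated). NaBH4/NaOH would reduce the C–Hg bond to give 35, which is hydrolysed to 36 as in step 23.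

## Further compounds

F1 | step 5 | tert-butyl 3-[(3S,5aS,6R,9aS)-3-hydroxy-2,2,5a-trimethyl-7-methylidenedecahydro-1-benzoxepin-6-yl]propanoate (exocyclic-methylene ester) | CC(C)(C)OC(=O)CC[C@H]1[C@]2(C)CC[C@H](O)C(C)(C)O[C@H]2CCC1=C
F2 | step 21 | N-phenylcarbamate of alcohol 27 | C[C@H]1CC[C@H](O[Si](C)(C)C(C)(C)C)C([C@H](OC(=O)Nc2ccccc2)C[C@@H]3OC3(C)C)=C1C
F3 | step 21 | primary iodide: (5aS,6S,7S,9aS)-3,3-ethylenedioxy-6-(2-iodoethyl)-2,2,5a,7-tetramethyl-7-(triethylsilyloxy)decahydro-1-benzoxepine | ICC[C@H]1[C@]2(C)CCC3(OCCO3)C(C)(C)O[C@H]2CC[C@]1(C)O[Si](CC)(CC)CC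
F4 | step 21 | alkyllithium derived from F3 | [Li]CC[C@H]1[C@]2(C)CCC3(OCCO3)C(C)(C)O[C@H]2CC[C@]1(C)O[Si](CC)(CC)CC
F5 | step 23 | allylic alcohol from 33: side chain =CH–CH2–CH(OH)–C(CH3)=CH2 with (S)-carbinol, silyl ethers retained | C[C@H]1CC[C@H](O[Si](C)(C)C(C)(C)C)/C(=C\C[C@H](O)C(C)=C)[C@@]1(C)CC[C@H]2[C@]3(C)CCC4(OCCO4)C(C)(C)O[C@H]3CC[C@]2(C)O[Si](CC)(CC)CC
F6 | step 23 | triol from F5 after desilylation | C[C@H]1CC[C@H](O)/C(=C\C[C@H](O)C(C)=C)[C@@]1(C)CC[C@H]2[C@]3(C)CCC4(OCCO4)C(C)(C)O[C@H]3CC[C@]2(C)O
F7 | step 23 | organomercurial trifluoroacetate: ketal 35 with one oxepene methyl as CH2Hg(OCOCF3) (that carbon unassigned) | C[C@H]1CC[C@@H]2OC(C)(C[Hg]OC(=O)C(F)(F)F)[C@@H](O)CC=C2[C@@]1(C)CC[C@H]1[C@]2(C)CCC3(OCCO3)C(C)(C)O[C@H]2CC[C@]1(C)O
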